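What ratio of other capture product to target does the flask hold early on and at the end?

- south-west: substrate 0.75 M; second nucleophile 3 M; gas 110 mM (held); run made earlier
- flask: substrate 1.5 M; second nucleophile 3.00 M; gas 110 mM (held); time 80 min

south-west run (percent of the substrate charged)

| time / min | other capture product / % | target / % |
|---|---|---|
| 8.00 | 34 | 11 |
| 12.0 | 46 | 16 |
| 20.0 | 49 | 19 |
| 25.0 | 53 | 23 |
| 40.0 | 61 | 28 |
| 60.0 | 60 | 32 |
| 90.0 | 62 | 26 |

(each reading ± 2 percentage points)

- at the start none of the gas is in solution

- ratio of other capture product to target at 30 s
- ratio of other capture product to target at 80 min

Dividing the rate of one product by the rate of the other removes time from the question. The split is the gain in other capture product over the gain in target between two readings, the selectivity factor of that stretch. In the south-west run it is 1.59 from 8.00 min to 40.0 min.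

The rungs of time come next. If target takes up gas one for one, the south-west run took up 10.3 mM min⁻¹ over its first 8.00 min. Gas therefore entered at least that fast, a pace that reaches saturation from nothing in 10.7 min. Held to that pace, gas over the first 30 s averages 2.58 mM, and the split scaled by saturation over that average gives 67.8 as a rough estimate of the early ratio from above.

Substrate follows. In the south-west run the two products hold 45.0% by 8.00 min, which as a reading gives a loss constant of 0.0747 min⁻¹ and a half-life of 9.28 min. That is far shorter than the 80 min of the flask, so the final ratio sums the whole run.

The split itself moves in the south-west run: the ratio of the readings is 3.09 up to 8.00 min, and the split after that is lower. Taking the first stretch as read and giving the remaining substrate the split, with the doubled charge assumed to change neither, yields 2.10 at the end.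

The forecast differs, with 35 (10 to 80) and 2.9 (2.2 to 3.8), on the ground that “double the substrate starves the gas”.

The flask gives 10.8 at 30 s and 2.08 at 80 min.

    substrate ⇌ intermediate (K = 0.0667, k = 0.0975 min⁻¹)
    second nucleophile + intermediate → other capture product (k = 1.21 L mol⁻¹ min⁻¹)
    second nucleophile ⇌ dormant form (K = 4.00, k = 0.0263 min⁻¹)
    gas ⇌ first nucleophile, rate k4*(csat - [first nucleophile]) (kL = 0.951 min⁻¹)
    target ⇌ isomer of the product (K = 0.210, k = 0.0102 min⁻¹)
    first nucleophile + intermediate → target (k = 12.9 L mol⁻¹ min⁻¹)

The flask's own split from 8.00 min to 40.0 min is 1.62. In the scheme, with the first nucleophile as the dissolved gas, the split is proportional to [second nucleophile] at a given [first nucleophile]. The neighbouring flask charged with 1.2 M of second nucleophile therefore reckons as 2.10 times 0.400, or 0.840. That neighbour gives 0.741 at 80.0 min, with other capture product at 37.6% and target at 50.8%.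

(The runs are calculated from invented constants.)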